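The earlier runs and the new flask were generated by integration for substances that don't exist, noise included.

**Your hunch.** The north run held 0.816 M of starting material at 0.833 h, close to the 0.83 M the flask starts from, with the same charges of free catalyst and second substrate. So when you guessed that the flask would behave like the rest of that run, I took the guess up and counted turnovers.

common to all: free catalyst 17 mM

| charge | starting material | second substrate | remark | time |
|---|---|---|---|---|
| north | 1.2 M | 0.415 M | run made earlier |  |
| north-west | 1.8 M | 0.415 M | run made earlier |  |
| south-east | 0.83 M | 0.21 M | run made earlier |  |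
| flask | 0.83 M | 0.415 M |  | 20 h |

| run | time / h | target / % | starting material / % |
|---|---|---|---|
| north | 0.833 | 26 | 68 |
| north | 1.33 | 41 | 52 |
| north | 2.00 | 61 | 34 |
| north | 3.00 | 83 | 8 |
| north | 5.00 | 89 | 0 |
| north | 8.00 | 78 | 0 |
| north | 12.0 | 59 | 0 |
| north-west | 0.833 | 19 | 78 |
| north-west | 1.33 | 31 | 69 |
| north-west | 2.00 | 46 | 53 |
| north-west | 3.00 | 62 | 31 |
| north-west | 5.00 | 88 | 1 |
| north-west | 8.00 | 79 | 0 |
| north-west | 12.0 | 64 | 0 |
| south-east | 0.833 | 42 | 57 |
| south-east | 1.50 | 66 | 28 |
| south-east | 3.00 | 92 | 1 |
| south-east | 6.00 | 77 | 1 |
| south-east | 12.0 | 61 | 0 |

(standard deviation of a reading: 1.5 percentage points)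

* time, not beyond 20 h, at which the flask holds most target
* the amount of target, in percent of the starting material charged, at that time
* the first time at which target reaches 45%, in the same percent

- steps that have been proposed: starting material + free catalyst <-> catalyst intermediate A; catalyst intermediate A -> free catalyst + target; second substrate + free catalyst <-> catalyst intermediate B; catalyst intermediate B -> free catalyst + second product; target -> over-reaction product

**The count.** The starting material of the flask asked for 48.8 turnovers of its catalyst. Between 0.833 h and 3.00 h the readings of the north run fell from 68% to 8% of its starting material, which read as 19.5 h⁻¹: the pace, meaning starting material consumed per catalyst charged per hour, the turnover frequency. At that pace I expected the flask through its starting material in 2.50 h, with the peak shortly after. The mark of 45% needed 22.0 turnovers, so I said 1.12 h.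

**The forecast.** It gave 3 h, 91% and 1 h, on the ground that “runs behave as near-saturated catalysis”, with a peak time later than my finish and a mark earlier than mine.

**The flask.** The flask peaked at 91.0% of target at 3.02 h and reached the mark at 1.01 h.

    starting material + free catalyst ⇌ catalyst intermediate A (K = 24.0 M⁻¹, k = 0.366 M⁻¹ s⁻¹)
    catalyst intermediate A → free catalyst + target (k = 0.00755 s⁻¹)
    second substrate + free catalyst ⇌ catalyst intermediate B (K = 5.70 M⁻¹, k = 0.0223 M⁻¹ s⁻¹)
    catalyst intermediate B → free catalyst + second product (k = 0.00388 s⁻¹)
    target → over-reaction product (k = 1.25 × 10⁻⁵ s⁻¹)

At that peak 1.01% of the starting material remained. The starting material gone from the flask by then came to about 48.3 turnovers, an average pace from the start of 16.0 h⁻¹, slower than my north-run figure. Up to the mark, counting target alone, its pace was 21.7 h⁻¹, faster than that figure.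

**A neighbour.** With 0.0043 M of free catalyst and the other charges as in the flask, the same count of starting material asked for 193 turnovers, or 9.90 h at my pace. Computed, that neighbour reached 74.1% at best and held 50.6% target at 20.0 h.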